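# Proposed synthesis of CNP0257794.1, (7S,8R,8′R)-7-hydroxy-9,9′-epoxylignan 19, by enantioselective carbenoid C–H insertion

Lignan numbering is used throughout: C7 is the carbinol carbon on ring A, C8 and C8′ are the oxolane CH carbons (C8 next to C7), C9 and C9′ are the oxolane CH2 carbons on C8 and C8′, and C7′ is the benzylic CH2 on ring B.

## Analysis of the target

Target 19 is a 3,4-disubstituted oxolane whose ring is built from O, C9, C8, C8′ and C9′. C8 carries the carbinol carbon C7 bonded to syringyl ring A, and C8′ carries the methylene C7′ bonded to syringyl ring B. The three contiguous stereocentres are 7S, 8R and 8′R. The two ring substituents are trans, and the C7 hydroxyl and C8′ are syn when the chain C9–C8–C7–ring A is drawn extended. The sensitive groups are two free 2,6-dimethoxyphenols, which oxidise easily, and a secondary benzylic alcohol para to a phenol. That alcohol ionises under acid (quinone methide formation, Friedel–Crafts closure onto ring B, dehydration) and is at risk under hydrogenolysis, so the last steps should be neither acidic nor reductive. The main difficulty is C8′: it is a plain tertiary CH with no neighbouring functional group, so it cannot be epimerised or corrected once formed. C7 lies outside the ring and needs acyclic control relative to C8. The strategy rests on one feature: C8′ is the middle carbon of the chain C9′–C8′–C7′ that joins the ring oxygen to ring B. If C9 is raised to an ester carbonyl, this chain becomes the alkoxy part of an ester and C8′ lies five atoms from C8, so a carbenoid at C8, flanked by the C9 ester and a C7 ketone, can reach a C8′–H bond.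

## Retrosynthetic reasoning

**O–Si bonds of 18.** The three hydroxyl groups of 19 are released last from the tris-silyl ether 18. Cutting O–Si bonds at the end means no free phenol or free benzylic alcohol has to survive earlier steps, and the forward reaction needs only a buffered fluoride source.

**Ring C–O bond (18 to 16).** Cutting one C–O bond of the oxolane gives the 1,4-diol 16. The two hydroxymethyl groups on C8 and C8′ are interchangeable as nucleophile and leaving-group carrier, so either monosulfonate, drawn as 17, closes to the same ring and no differentiation is needed. O7 must stay blocked, because a free O7 could attack C9′ and give the isomeric 2-aryl oxolane.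

**Oxidation level of C9 (16 to 15 to 14).** Diol 16 comes from lactone 15 by hydride reduction, and 15 is the silyl ether of hydroxy lactone 14. Keeping C9 as a lactone carbonyl up to this point is what makes both the C7 reduction and the key step possible.

**C7–H bond (14 to 13).** The C7 stereocentre is traced back to the ketone of 13. In 13 the ketone is β to the lactone carbonyl, so C8 is configurationally mobile and tied to C8′ by the trans preference. The reduction therefore only has to choose a face of the ketone, which a chiral transfer-hydrogenation catalyst can do.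

**C8–C8′ bond (13 to 12), the key disconnection.** C8–C8′ is the bond that joins the two phenylpropanoid halves. Cutting it opens the lactone to the acyclic diazo keto ester 12, in which the halves are held together only by an ester. No other cut removes a ring, a skeletal bond and the uncorrectable centre C8′ in one stroke. The forward reaction must pick one of the two enantiotopic hydrogens on C8′ and must prefer this methylene over its two neighbours.

**C8=N2 (12 to 11).** The diazo group is placed on the active methylene of β-keto ester 11 by diazo transfer from a sulfonyl azide. This is reliable and keeps the risk of the route in the key step.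

**Ester C9–O and C7–C8 bonds (11 to 9 and 4; 9 to 7 and 8).** Keto ester 11 is split at the ester oxygen into alcohol 4 and an aroylacetyl unit. That unit is delivered as the aroylketene 10, which forms on heating the acyl Meldrum's acid 9, so 4 and 9 can be used in equal amounts without base. Compound 9 comes from acid 7 and Meldrum's acid 8, which supplies C8 and C9.

**Protecting groups and the propanol chain (7 to 5; 4 to 2 to 1).** Acid 7 is syringic acid 5 with its phenol silylated, reached through the bis-silyl compound 6. Alcohol 4 comes from the allylphenol 1, whose allyl group already contains C7′, C8′ and C9′: silylation gives 2, and anti-Markovnikov hydration through the borane adduct 3 gives 4.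

## Alternatives that were turned down

**Alternative 1: tandem conjugate addition and alkylation on a chiral butenolide.**
- Disconnection: C7–C8 and C8′–C7′, on a preformed four-carbon unit C9–C8–C8′–C9′.
- Forward key step: a lithiated 2-aryl-1,3-dithiane, serving as the C7 acyl anion, adds 1,4 to (5R)-5-(menthyloxy)furan-2(5H)-one A1 on the face away from the menthyloxy group. The resulting lactone enolate is then benzylated trans to the new substituent by a benzylic bromide carrying ring B, giving the trisubstituted lactone A2.
- For it: two C–C bonds and both ring stereocentres are set in one flask under auxiliary control that is well understood and gives crystalline material. On the security of C8′ and C8 this alternative is stronger than the chosen route.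
- Against it for this target: A2 is far from 19. The lactone and the acetal carbon must be reduced, the diol cyclised and the dithiane removed with thiophilic or oxidative reagents next to two electron-rich rings. The resulting ketone sits on a plain oxolane with no second carbonyl to direct its reduction. Benzyl ethers would then be removed by hydrogenolysis beside a benzylic alcohol. With the preparation of three components the step count is no lower.
- Comparison: the chosen route trades auxiliary-secured stereocontrol for a catalytic step, but it delivers C7 as a ketone inside a 1,3-dicarbonyl, where both catalyst-controlled and chelation-controlled reduction are available. It also needs no sulfur chemistry and ends with fluoride.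

**Alternative 2: gold-catalysed hydroxycyclisation of a propargyl (Z)-cinnamyl ether.**
- Disconnection: C8–C8′ and C7–O.
- Forward key step: a cationic monovalent gold complex activates the alkyne of a propargyl (Z)-3-arylallyl ether. Alkene carbon C8 attacks the internal alkyne carbon and closes the oxolane, and water adds to C7 anti to the new bond, giving the methylidene oxolane A3.
- For it: the ring is formed directly at the ether oxidation level, the C7/C8 relation follows stereospecifically from the alkene geometry, and the route to A3 is shorter than the chosen route to 14. On step economy up to that point it is stronger.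
- Against it for this target: the absolute configuration would depend on enantioselective gold catalysis, which is strongly substrate dependent, and a benzylic cation stabilised by the electron-rich ring can erode the anti addition. A3 also lacks ring B. Turning the methylidene group into the trans arylmethyl group sets C8′ late and under substrate control. Undirected hydroboration or hydrogenation delivers hydrogen anti to the C8 substituent and thus gives the cis ring, so a hydroxyl-directed reduction of a derived arylmethylidene would be needed.
- Comparison: the chosen route sets C8′ first, in the step designed for it, and leaves only correctable centres (C8 by equilibration, C7 by reduction) for later.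

**Alternative 3: carbonyl ylide cycloaddition that builds the oxolane last.**
- Disconnection: C8–C9 and C8′–C9′.
- Forward key step: the parent carbonyl ylide, released by CsF from a chloromethyl silylmethyl ether, adds across an (E)-4-arylbut-2-enoyl oxazolidinone that carries the appropriate auxiliary enantiomer, giving the acyl oxazolidinone A4.
- For it: the trans ring relation is guaranteed by the E alkene, which is stronger than the equilibration used in the chosen route, and the ring is again formed as an ether.
- Against it for this target: the unstabilised ylide is short-lived, and facial control by an oxazolidinone in a thermal, non-chelated dipolar cycloaddition is modest. The dipolarophile can also slip into conjugation with ring B under basic fluoride. After the cycloaddition C7 is still missing: the imide must be converted into an aryl ketone and reduced without a directing carbonyl, and the benzyl ether must then be removed reductively.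
- Comparison: the chosen route has both aryl rings and every skeletal carbon in place after its key step, and keeps a carbonyl next to C8 to steer the C7 reduction.

Key step: step 7

## Remarks before the steps

- Assumption: 2,6-dimethoxy-4-(prop-2-en-1-yl)phenol 1 (4-allylsyringol) is taken as a commercial starting material, so that the 3-arylpropanol is reached in two steps.
- Assumption: the sense of induction of Rh2(PTTL)4, dirhodium tetrakis[N-phthaloyl-tert-leucinate], with diazo keto ester 12 cannot be predicted with confidence. The route is written for the catalyst antipode that gives the 4R lactone.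
- Remark: C8 is designated S in the lactones 13–15 and R in 16–19. The spatial arrangement is the same throughout; the descriptor changes because the lactone carbonyl outranks C7 in the sequence rule.
- Abbreviation in the steps: Ar = 3,5-dimethoxy-4-(triisopropylsilyloxy)phenyl. Full names are in the compound list.

## Route

Step 1
Reactants: 1 2,6-dimethoxy-4-(prop-2-en-1-yl)phenol
Product: 2 [2,6-dimethoxy-4-(prop-2-en-1-yl)phenoxy]triisopropylsilane
Conditions: TIPSCl, imidazole, DMF, 50 °C
Reagents that add atoms: chlorotriisopropylsilane (TIPSCl), CC(C)[Si](Cl)(C(C)C)C(C)C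
Why: Imidazole-promoted O-silylation of a phenol; the two flanking methoxy groups slow the reaction, hence warm DMF, and the allyl group is inert.

Step 2
Reactants: 2 [2,6-dimethoxy-4-(prop-2-en-1-yl)phenoxy]triisopropylsilane
Product: 4 3-Ar-propan-1-ol, via B-alkyl-9-BBN adduct 3 (not isolated)
Conditions: 9-BBN, THF, 0 °C → rt; then NaBO3·4H2O, H2O, rt
Reagents that add atoms: sodium perborate, [Na+].[Na+].O[B-]1(O)OO[B-](O)(O)OO1
Why: Hydroboration–oxidation; 9-BBN places boron on the terminal carbon of an allylarene with high anti-Markovnikov selectivity, and perborate oxidises the C–B bond under nearly neutral conditions that spare the aryl silyl ether.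

Step 3
Reactants: 5 4-hydroxy-3,5-dimethoxybenzoic acid (syringic acid)
Product: 7 3,5-dimethoxy-4-(triisopropylsilyloxy)benzoic acid, via bis-silylated syringate 6 (not isolated)
Conditions: TIPSCl (2.4 equiv), imidazole, DMF, 50 °C; then K2CO3, THF–MeOH–H2O, 0 °C; acidify to pH 4
Reagents that add atoms: chlorotriisopropylsilane (TIPSCl), CC(C)[Si](Cl)(C(C)C)C(C)C
Why: Exhaustive silylation gives the silyl ether–silyl ester 6; a silyl ester is cleaved by cold aqueous carbonate far faster than a hindered aryl triisopropylsilyl ether, which leaves acid 7.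

Step 4
Reactants: 7 3,5-dimethoxy-4-(triisopropylsilyloxy)benzoic acid; 8 2,2-dimethyl-1,3-dioxane-4,6-dione (Meldrum's acid)
Product: 9 5-[Ar(hydroxy)methylidene]-2,2-dimethyl-1,3-dioxane-4,6-dione
Conditions: DCC, DMAP, CH2Cl2, 0 °C → rt
Reagents that add atoms: none
Why: Carbodiimide/DMAP C-acylation of Meldrum's acid by an activated aryl carboxylic acid; the acid has no ortho substituent and the product is stabilised as its enol.

Step 5
Reactants: 9 5-[Ar(hydroxy)methylidene]-2,2-dimethyl-1,3-dioxane-4,6-dione; 4 3-Ar-propan-1-ol
Product: 11 3-Ar-propyl 3-Ar-3-oxopropanoate, via aroylketene 10 (not isolated)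
Conditions: toluene, 100 °C
Reagents that add atoms: none
Why: Thermolysis of an acyl Meldrum's acid releases aroylketene 10 by loss of acetone and CO2, and the primary alcohol 4 adds to the ketene to give the β-keto ester. No acid or base is needed, so both silyl ethers survive.

Step 6
Reactants: 11 3-Ar-propyl 3-Ar-3-oxopropanoate
Product: 12 3-Ar-propyl 2-diazo-3-Ar-3-oxopropanoate
Conditions: 4-acetamidobenzenesulfonyl azide, Et3N, MeCN, 0 °C → rt
Reagents that add atoms: 4-acetamidobenzenesulfonyl azide, CC(=O)Nc1ccc(cc1)S(=O)(=O)N=[N+]=[N-]
Why: Regitz diazo transfer to a methylene flanked by ketone and ester; triethylamine is basic enough and the sulfonamide by-product is easily removed.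

Step 7
Reactants: 12 3-Ar-propyl 2-diazo-3-Ar-3-oxopropanoate
Product: 13 (3S,4R)-3-(Ar-carbonyl)-4-(Ar-methyl)oxolan-2-one
Conditions: Rh2(PTTL)4 (2 mol %, used as whichever enantiomer delivers 13), CH2Cl2, 40 °C, slow addition of 12
Reagents that add atoms: none
Why: Proposed new method: the dirhodium tetracarboxylate expels N2 from 12 to give an electrophilic acceptor/acceptor carbenoid at C8, which inserts into a C8′–H bond through a concerted three-centre transition state with hydride-transfer character and so forms C8–C8′. The closest known reaction types are the chiral dirhodium-catalysed 1,5-insertion of 3-arylpropyl diazoacetates to 4-(arylmethyl)oxolan-2-ones and the achiral dirhodium-catalysed lactonisation of alkyl 2-diazo-3-oxo esters; enantiotopic C–H selection with a 2-diazo-3-aryl-3-oxopropanoate is the untested element. The oxolan-2-one closes by 1,5-insertion, the five-membered transition ring comprising C8, C9, the ester oxygen, C9′ and C8′. C8′ is set by the chiral pocket of the four N-phthaloyl-tert-leucinate ligands, which must tell apart the two enantiotopic hydrogens of a methylene whose neighbours (OCH2 and ArCH2) differ clearly in size and polarity. C8 lies between the ketone and lactone carbonyls, is epimerisable, and is expected to rest trans to the arylmethyl group under thermodynamic control. The step needs site selectivity for C8′–H: the C9′–H bonds are deactivated by the adjacent acyloxy oxygen and would give a strained four-membered lactone, and the benzylic C7′–H bonds can be reached only through a six-membered transition ring, which ester-tethered dirhodium carbenoids disfavour. It also needs chemoselectivity against attack on the electron-rich ring B and against carbene dimerisation, which the distance to ring B, the bulky silyl ethers and slow addition at high dilution should secure.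

Step 8
Reactants: 13 (3S,4R)-3-(Ar-carbonyl)-4-(Ar-methyl)oxolan-2-one
Product: 14 (3S,4R)-3-[(S)-Ar(hydroxy)methyl]-4-(Ar-methyl)oxolan-2-one
Conditions: RuCl[(S,S)-TsDPEN](p-cymene) (2 mol %), HCO2H–Et3N (5:2), CH2Cl2, 30 °C
Reagents that add atoms: none
Why: Noyori-type asymmetric transfer hydrogenation of an aryl ketone, a known reaction class for β-keto esters and 2-acyl lactones with dynamic kinetic resolution. By the usual aryl-ketone model the (S,S) ligand should deliver hydride to the face that gives 7S, while C8 equilibrates through the enol and reacts through the less hindered trans epimer. Because C7 is set by the catalyst, any minor enantiomer of 13 is carried into a separable diastereomer.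

Step 9
Reactants: 14 (3S,4R)-3-[(S)-Ar(hydroxy)methyl]-4-(Ar-methyl)oxolan-2-one
Product: 15 (3S,4R)-3-{(S)-Ar[(tert-butyldimethylsilyl)oxy]methyl}-4-(Ar-methyl)oxolan-2-one
Conditions: TBSOTf, 2,6-lutidine, CH2Cl2, −78 → 0 °C
Reagents that add atoms: tert-butyldimethylsilyl trifluoromethanesulfonate (TBSOTf), CC(C)(C)[Si](C)(C)OS(=O)(=O)C(F)(F)F
Why: Silyl triflate/lutidine silylation of a hindered secondary alcohol; low temperature and a non-nucleophilic base avoid retro-aldol cleavage and β-elimination of the β-hydroxy lactone. The ether later keeps O7 out of the ring closure.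

Step 10
Reactants: 15 (3S,4R)-3-{(S)-Ar[(tert-butyldimethylsilyl)oxy]methyl}-4-(Ar-methyl)oxolan-2-one
Product: 16 (2R,3R)-2-{(S)-Ar[(tert-butyldimethylsilyl)oxy]methyl}-3-(Ar-methyl)butane-1,4-diol
Conditions: LiAlH4, THF, 0 °C; H2O/NaOH work-up
Reagents that add atoms: none
Why: Hydride reduction of a lactone to the 1,4-diol; aryl and alkyl silyl ethers tolerate LiAlH4 at 0 °C and no stereocentre is touched.

Step 11
Reactants: 16 (2R,3R)-2-{(S)-Ar[(tert-butyldimethylsilyl)oxy]methyl}-3-(Ar-methyl)butane-1,4-diol
Product: 18 tert-butyl{(S)-Ar[(3R,4R)-4-(Ar-methyl)oxolan-3-yl]methoxy}dimethylsilane, via primary monotosylate 17 (not isolated)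
Conditions: TsCl (1.1 equiv), pyridine, DMAP (cat.), CH2Cl2, 0 → 40 °C
Reagents that add atoms: none
Why: Monosulfonylation of one primary hydroxyl followed by intramolecular Williamson-type 5-exo-tet displacement by the other. Either hydroxyl may be sulfonylated first, since both monotosylates close to the same oxolane, and neither C8 nor C8′ is a reacting centre.

Step 12
Reactants: 18 tert-butyl{(S)-Ar[(3R,4R)-4-(Ar-methyl)oxolan-3-yl]methoxy}dimethylsilane
Product: 19 4-{[(3R,4R)-4-[(S)-hydroxy(4-hydroxy-3,5-dimethoxyphenyl)methyl]oxolan-3-yl]methyl}-2,6-dimethoxyphenol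
Conditions: TBAF, AcOH, THF, 0 °C → rt
Reagents that add atoms: none
Why: Fluoride cleavage of two aryl silyl ethers and one alkyl silyl ether. Acetic acid buffering keeps the medium from turning strongly basic once the phenols are free, and the step avoids the acid and hydrogenolysis conditions that endanger the benzylic alcohol.

## Compound list

1 | 2,6-dimethoxy-4-(prop-2-en-1-yl)phenol | C=CCc1cc(OC)c(O)c(OC)c1 | starting material
2 | [2,6-dimethoxy-4-(prop-2-en-1-yl)phenoxy]triisopropylsilane | C=CCc1cc(OC)c(O[Si](C(C)C)(C(C)C)C(C)C)c(OC)c1 | intermediate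
3 | 9-{3-[3,5-dimethoxy-4-(triisopropylsilyloxy)phenyl]propyl}-9-borabicyclo[3.3.1]nonane | COc1cc(CCCB2C3CCCC2CCC3)cc(OC)c1O[Si](C(C)C)(C(C)C)C(C)C | intermediate
4 | 3-[3,5-dimethoxy-4-(triisopropylsilyloxy)phenyl]propan-1-ol | COc1cc(CCCO)cc(OC)c1O[Si](C(C)C)(C(C)C)C(C)C | intermediate
5 | 4-hydroxy-3,5-dimethoxybenzoic acid (syringic acid) | COc1cc(cc(OC)c1O)C(O)=O | starting material
6 | triisopropylsilyl 3,5-dimethoxy-4-(triisopropylsilyloxy)benzoate | COc1cc(cc(OC)c1O[Si](C(C)C)(C(C)C)C(C)C)C(=O)O[Si](C(C)C)(C(C)C)C(C)C | intermediate
7 | 3,5-dimethoxy-4-(triisopropylsilyloxy)benzoic acid | COc1cc(cc(OC)c1O[Si](C(C)C)(C(C)C)C(C)C)C(O)=O | intermediate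
8 | 2,2-dimethyl-1,3-dioxane-4,6-dione (Meldrum's acid) | CC1(C)OC(=O)CC(=O)O1 | starting material
9 | 5-{[3,5-dimethoxy-4-(triisopropylsilyloxy)phenyl](hydroxy)methylidene}-2,2-dimethyl-1,3-dioxane-4,6-dione | COc1cc(cc(OC)c1O[Si](C(C)C)(C(C)C)C(C)C)C(O)=C1C(=O)OC(C)(C)OC1=O | intermediate
10 | 1-[3,5-dimethoxy-4-(triisopropylsilyloxy)phenyl]prop-2-ene-1,3-dione (aroylketene) | COc1cc(cc(OC)c1O[Si](C(C)C)(C(C)C)C(C)C)C(=O)C=C=O | intermediate
11 | 3-[3,5-dimethoxy-4-(triisopropylsilyloxy)phenyl]propyl 3-[3,5-dimethoxy-4-(triisopropylsilyloxy)phenyl]-3-oxopropanoate | COc1cc(CCCOC(=O)CC(=O)c2cc(OC)c(O[Si](C(C)C)(C(C)C)C(C)C)c(OC)c2)cc(OC)c1O[Si](C(C)C)(C(C)C)C(C)C | intermediate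
12 | 3-[3,5-dimethoxy-4-(triisopropylsilyloxy)phenyl]propyl 2-diazo-3-[3,5-dimethoxy-4-(triisopropylsilyloxy)phenyl]-3-oxopropanoate | COc1cc(CCCOC(=O)C(=[N+]=[N-])C(=O)c2cc(OC)c(O[Si](C(C)C)(C(C)C)C(C)C)c(OC)c2)cc(OC)c1O[Si](C(C)C)(C(C)C)C(C)C | intermediate
13 | (3S,4R)-3-[3,5-dimethoxy-4-(triisopropylsilyloxy)benzoyl]-4-{[3,5-dimethoxy-4-(triisopropylsilyloxy)phenyl]methyl}oxolan-2-one | O=C1OC[C@H](Cc2cc(OC)c(O[Si](C(C)C)(C(C)C)C(C)C)c(OC)c2)[C@H]1C(=O)c1cc(OC)c(O[Si](C(C)C)(C(C)C)C(C)C)c(OC)c1 | intermediate
14 | (3S,4R)-3-{(S)-[3,5-dimethoxy-4-(triisopropylsilyloxy)phenyl](hydroxy)methyl}-4-{[3,5-dimethoxy-4-(triisopropylsilyloxy)phenyl]methyl}oxolan-2-one | O=C1OC[C@H](Cc2cc(OC)c(O[Si](C(C)C)(C(C)C)C(C)C)c(OC)c2)[C@H]1[C@H](O)c1cc(OC)c(O[Si](C(C)C)(C(C)C)C(C)C)c(OC)c1 | intermediate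
15 | (3S,4R)-3-{(S)-[(tert-butyldimethylsilyl)oxy][3,5-dimethoxy-4-(triisopropylsilyloxy)phenyl]methyl}-4-{[3,5-dimethoxy-4-(triisopropylsilyloxy)phenyl]methyl}oxolan-2-one | O=C1OC[C@H](Cc2cc(OC)c(O[Si](C(C)C)(C(C)C)C(C)C)c(OC)c2)[C@H]1[C@H](O[Si](C)(C)C(C)(C)C)c1cc(OC)c(O[Si](C(C)C)(C(C)C)C(C)C)c(OC)c1 | intermediate
16 | (2R,3R)-2-{(S)-[(tert-butyldimethylsilyl)oxy][3,5-dimethoxy-4-(triisopropylsilyloxy)phenyl]methyl}-3-{[3,5-dimethoxy-4-(triisopropylsilyloxy)phenyl]methyl}butane-1,4-diol | COc1cc(C[C@@H](CO)[C@H](CO)[C@H](O[Si](C)(C)C(C)(C)C)c2cc(OC)c(O[Si](C(C)C)(C(C)C)C(C)C)c(OC)c2)cc(OC)c1O[Si](C(C)C)(C(C)C)C(C)C | intermediate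
17 | (2R,3R)-3-{(S)-[(tert-butyldimethylsilyl)oxy][3,5-dimethoxy-4-(triisopropylsilyloxy)phenyl]methyl}-2-{[3,5-dimethoxy-4-(triisopropylsilyloxy)phenyl]methyl}-4-hydroxybutyl 4-methylbenzenesulfonate | COc1cc(C[C@@H](COS(=O)(=O)c2ccc(C)cc2)[C@H](CO)[C@H](O[Si](C)(C)C(C)(C)C)c2cc(OC)c(O[Si](C(C)C)(C(C)C)C(C)C)c(OC)c2)cc(OC)c1O[Si](C(C)C)(C(C)C)C(C)C | intermediate
18 | tert-butyl{(S)-[3,5-dimethoxy-4-(triisopropylsilyloxy)phenyl][(3R,4R)-4-{[3,5-dimethoxy-4-(triisopropylsilyloxy)phenyl]methyl}oxolan-3-yl]methoxy}dimethylsilane | COc1cc(C[C@H]2COC[C@@H]2[C@H](O[Si](C)(C)C(C)(C)C)c2cc(OC)c(O[Si](C(C)C)(C(C)C)C(C)C)c(OC)c2)cc(OC)c1O[Si](C(C)C)(C(C)C)C(C)C | intermediate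
19 | 4-{[(3R,4R)-4-[(S)-hydroxy(4-hydroxy-3,5-dimethoxyphenyl)methyl]oxolan-3-yl]methyl}-2,6-dimethoxyphenol | COc1cc(C[C@H]2COC[C@@H]2[C@H](O)c2cc(OC)c(O)c(OC)c2)cc(OC)c1O | target

## Step count and least certain steps

Total step count: 12. Longest linear sequence: 10 steps (from 5 through steps 3–12, or equally from 1 through steps 1, 2 and 5–12).

**Step 7 (key step, carries the label "Proposed new method:").** The most likely failure is weak discrimination between the two enantiotopic C8′–H bonds, because an acceptor/acceptor carbenoid is more reactive and less selective than the diazoacetate-derived carbenoids for which such selection is established. Loss of material through insertion at the benzylic C7′–H, closure of a four-membered lactone at C9′–H or attack on ring B is also possible.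

The fallback uses known chemistry and sets out from alcohol 4. Acylation with bromoacetyl bromide should give 3-[3,5-dimethoxy-4-(triisopropylsilyloxy)phenyl]propyl bromoacetate F1. N,N′-Ditosylhydrazine and DBU should convert this into 3-[3,5-dimethoxy-4-(triisopropylsilyloxy)phenyl]propyl diazoacetate F2. The chiral dirhodium carboxamidate Rh2(MPPIM)4, dirhodium tetrakis[methyl 2-oxo-1-(3-phenylpropanoyl)imidazolidine-4-carboxylate], in the antipode that gives the R lactone, should then cyclise F2 by the established diazoacetate insertion to (4R)-4-{[3,5-dimethoxy-4-(triisopropylsilyloxy)phenyl]methyl}oxolan-2-one F3. The lithium enolate of F3 (LiN(SiMe3)2, 2 equiv, THF, −78 °C) is C-acylated with 3,5-dimethoxy-4-(triisopropylsilyloxy)benzoyl chloride F4, made from acid 7 with oxalyl chloride and catalytic DMF. The acylation places the aroyl group trans to the arylmethyl group and returns to the route at keto lactone 13.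

**Step 8.** Facial selectivity may be poor if the hydride trajectory preferred by the catalyst opposes the intrinsic bias of the trans lactone, or if the catalyst reduces the minor cis C8 epimer faster and drains material into the cis series. The electron-rich ketone may also react slowly.

The fallback replaces catalyst control by substrate control and sets out from 13. Zn(BH4)2 in Et2O at −20 °C should bind the ketone and lactone carbonyls in a chelate. Hydride then enters from the face remote from the ring, which by the chelate model gives the same syn, 7S isomer and rejoins the route at 14. The enantiomeric purity is then only what step 7 delivers.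

**Step 11.** A second sulfonylation may outrun ring closure, or the C7 silyl group may migrate to O9 and allow O7 to close onto C9′.

The fallback avoids the free diol and sets out from lactone 15. Partial reduction with iBu2AlH in CH2Cl2 at −78 °C should give (3S,4R)-3-{(S)-[(tert-butyldimethylsilyl)oxy][3,5-dimethoxy-4-(triisopropylsilyloxy)phenyl]methyl}-4-{[3,5-dimethoxy-4-(triisopropylsilyloxy)phenyl]methyl}oxolan-2-ol F5 as an anomeric mixture. Ionic deoxygenation with Et3SiH and BF3·OEt2 at −78 °C, through the cyclic oxocarbenium ion, should give the oxolane directly and rejoin the route at 18.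

**Step 12.** Cleavage of the hindered secondary tert-butyldimethylsilyl ether may be slow, and forcing it with basic fluoride after the phenols are free may trigger decomposition of the p-hydroxybenzylic alcohol through a quinone methide.

The fallback changes the O7 protecting group and sets out from 14. Et3SiOTf and 2,6-lutidine should give (3S,4R)-3-{(S)-[3,5-dimethoxy-4-(triisopropylsilyloxy)phenyl](triethylsilyloxy)methyl}-4-{[3,5-dimethoxy-4-(triisopropylsilyloxy)phenyl]methyl}oxolan-2-one F6. LiAlH4 should reduce it to (2R,3R)-2-{(S)-[3,5-dimethoxy-4-(triisopropylsilyloxy)phenyl](triethylsilyloxy)methyl}-3-{[3,5-dimethoxy-4-(triisopropylsilyloxy)phenyl]methyl}butane-1,4-diol F7. TsCl and pyridine should close this to triethyl{(S)-[3,5-dimethoxy-4-(triisopropylsilyloxy)phenyl][(3R,4R)-4-{[3,5-dimethoxy-4-(triisopropylsilyloxy)phenyl]methyl}oxolan-3-yl]methoxy}silane F8. Its three silyl groups should all fall to TBAF/AcOH at 0 °C, arriving at 19.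

## Further compounds

F1 | step 7 | 3-[3,5-dimethoxy-4-(triisopropylsilyloxy)phenyl]propyl bromoacetate | COc1cc(CCCOC(=O)CBr)cc(OC)c1O[Si](C(C)C)(C(C)C)C(C)C
F2 | step 7 | 3-[3,5-dimethoxy-4-(triisopropylsilyloxy)phenyl]propyl diazoacetate | COc1cc(CCCOC(=O)C=[N+]=[N-])cc(OC)c1O[Si](C(C)C)(C(C)C)C(C)C
F3 | step 7 | (4R)-4-{[3,5-dimethoxy-4-(triisopropylsilyloxy)phenyl]methyl}oxolan-2-one | O=C1OC[C@H](Cc2cc(OC)c(O[Si](C(C)C)(C(C)C)C(C)C)c(OC)c2)C1
F4 | step 7 | 3,5-dimethoxy-4-(triisopropylsilyloxy)benzoyl chloride | COc1cc(cc(OC)c1O[Si](C(C)C)(C(C)C)C(C)C)C(Cl)=O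
F0 | step 8 | none | none
F5 | step 11 | (3S,4R)-3-{(S)-[(tert-butyldimethylsilyl)oxy][3,5-dimethoxy-4-(triisopropylsilyloxy)phenyl]methyl}-4-{[3,5-dimethoxy-4-(triisopropylsilyloxy)phenyl]methyl}oxolan-2-ol (anomeric mixture) | OC1OC[C@H](Cc2cc(OC)c(O[Si](C(C)C)(C(C)C)C(C)C)c(OC)c2)[C@H]1[C@H](O[Si](C)(C)C(C)(C)C)c1cc(OC)c(O[Si](C(C)C)(C(C)C)C(C)C)c(OC)c1
F6 | step 12 | (3S,4R)-3-{(S)-[3,5-dimethoxy-4-(triisopropylsilyloxy)phenyl](triethylsilyloxy)methyl}-4-{[3,5-dimethoxy-4-(triisopropylsilyloxy)phenyl]methyl}oxolan-2-one | O=C1OC[C@H](Cc2cc(OC)c(O[Si](C(C)C)(C(C)C)C(C)C)c(OC)c2)[C@H]1[C@H](O[Si](CC)(CC)CC)c1cc(OC)c(O[Si](C(C)C)(C(C)C)C(C)C)c(OC)c1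
F7 | step 12 | (2R,3R)-2-{(S)-[3,5-dimethoxy-4-(triisopropylsilyloxy)phenyl](triethylsilyloxy)methyl}-3-{[3,5-dimethoxy-4-(triisopropylsilyloxy)phenyl]methyl}butane-1,4-diol | COc1cc(C[C@@H](CO)[C@H](CO)[C@H](O[Si](CC)(CC)CC)c2cc(OC)c(O[Si](C(C)C)(C(C)C)C(C)C)c(OC)c2)cc(OC)c1O[Si](C(C)C)(C(C)C)C(C)C
F8 | step 12 | triethyl{(S)-[3,5-dimethoxy-4-(triisopropylsilyloxy)phenyl][(3R,4R)-4-{[3,5-dimethoxy-4-(triisopropylsilyloxy)phenyl]methyl}oxolan-3-yl]methoxy}silane | COc1cc(C[C@H]2COC[C@@H]2[C@H](O[Si](CC)(CC)CC)c2cc(OC)c(O[Si](C(C)C)(C(C)C)C(C)C)c(OC)c2)cc(OC)c1O[Si](C(C)C)(C(C)C)C(C)C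
A1 | alternative 1 | (5R)-5-{[(1R,2S,5R)-5-methyl-2-(propan-2-yl)cyclohexyl]oxy}furan-2(5H)-one | O=C1O[C@@H](O[C@@H]2C[C@H](C)CC[C@H]2C(C)C)C=C1
A2 | alternative 1 | (3R,4R,5R)-3-[(4-benzyloxy-3,5-dimethoxyphenyl)methyl]-4-[2-(4-benzyloxy-3,5-dimethoxyphenyl)-1,3-dithian-2-yl]-5-{[(1R,2S,5R)-5-methyl-2-(propan-2-yl)cyclohexyl]oxy}oxolan-2-one | O=C1O[C@@H](O[C@@H]2C[C@H](C)CC[C@H]2C(C)C)[C@H](C2(SCCCS2)c2cc(OC)c(OCc3ccccc3)c(OC)c2)[C@H]1Cc1cc(OC)c(OCc2ccccc2)c(OC)c1
A3 | alternative 2 | 4-{(S)-hydroxy[(3R)-4-methylideneoxolan-3-yl]methyl}-2,6-dimethoxyphenyl 2,2-dimethylpropanoate | C=C1COC[C@@H]1[C@H](O)c1cc(OC)c(OC(=O)C(C)(C)C)c(OC)c1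
A4 | alternative 3 | 4-benzyl-3-{[(3R,4R)-4-[(4-benzyloxy-3,5-dimethoxyphenyl)methyl]oxolan-3-yl]carbonyl}-1,3-oxazolidin-2-one (the SMILES omits the configuration of the auxiliary) | O=C1OCC(Cc2ccccc2)N1C(=O)[C@H]1COC[C@@H]1Cc1cc(OC)c(OCc2ccccc2)c(OC)c1
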